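The readings come from a simulation with constants of no real substance, and the scatter is random.

The target in this flask is a middle stage: the free catalyst makes it from the substrate, and a proposed uncatalysed step passes it on to isomer of the product A.

common to all: substrate 0.050 M; free catalyst 0.26 mol%

| charge | remark | time |
|---|---|---|
| ochre | the very flask that is asked about, followed so far |  |
| flask |  | 12 h |

ochre run (percent of the substrate charged)

| time / h | target / % | substrate / % |
|---|---|---|
| 1.33 | 37.5 | 40.0 |
| 2.50 | 30.5 | 33.6 |
| 4.00 | 24.6 | 29.6 |
| 5.00 | 22.2 | 28.3 |
| 6.00 | 20.2 | 28.1 |
| 8.00 | 19.3 | 26.6 |

(standard deviation of a reading: 0.5 percentage points)

- east: at 12 h add substrate, 50.0% of the amount charged, then wait 12 h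
- north-west: at 12 h add free catalyst, 100% of the amount charged, then wait 12 h
- south: at 12 h take out 90% of the target then present, then wait 12 h
- north: change nothing and wait 12 h more

* target, in percent of the substrate first charged, at 12 h
* which option adds most target ("none" when 2 percentage points or less is all one gets) (east / north-west / south / north / none)
* target present, with what was taken out counted in, in percent of the substrate first charged, after east
* target present, with what was taken out counted in, in percent of the substrate first charged, after north

- what is taken out of target is counted as made
- the earlier runs were read with a standard deviation of 0.5 percentage points
- steps that have been proposed: substrate + free catalyst <-> target + free catalyst; target <-> isomer of the product A; isomer of the product A + free catalyst <-> isomer of the product B + free catalyst; 2 free catalyst -> spent catalyst A; free catalyst <-> dormant form; free catalyst -> spent catalyst B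
- additions bring no volume worth counting

*What do you follow?* The share s, meaning target divided by converted substrate, where converted substrate C is the charge minus the substrate still present. Dividing by C takes the supply out of the picture.

*What does s do?* At 4.00 h, 6.00 h and 8.00 h it reads 34.9%, 28.1% and 26.3%. The steps are 6.8 percentage points and then 1.8 points, a ratio of 0.263, so it behaves like a first-order lag with time constant τ of about 1.50 h.

*Isn't that two differences of noisy readings?* Yes. The target reading alone puts about 0.68 points of scatter on each share, so τ is rough and I use s as read. I take it as the late end, a split held by an equilibrium, which is thermodynamic control against the kinetic control of the early end.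

*And joining the ends?* Target is s times C. Substrate moved 1.5 points over the last interval, so I take C as steady, and my estimate for 12 h is the last reading, 19.3%.

*Which option?* South takes out a fraction 90% of the target, and the pool re-splits at s because τ is shorter than the wait. The gain is that fraction times target times (one minus s), or 13 points. At this s, east or north-west needs 7.6 points more converted substrate to pass the margin.

The forecast gives 17.8% (16.3% to 19%), below my figure. It also gives 20% after east and 18% after north, and it chooses south: "Removing 90 % of target pulls isomer back".

    substrate + free catalyst ⇌ target + free catalyst, rate k1*[substrate]*[free catalyst] forward; the back reaction follows from the equilibrium constant (K = 2.60, k = 21700 L mol⁻¹ h⁻¹)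
    target ⇌ isomer of the product A (K = 2.40, k = 0.555 h⁻¹)
    isomer of the product A + free catalyst ⇌ isomer of the product B + free catalyst, rate k3*[free catalyst]*[isomer of the product A] forward; the back reaction follows from the equilibrium constant (K = 4.31, k = 5620 L mol⁻¹ h⁻¹)
    2 free catalyst → spent catalyst A (k = 5780 L mol⁻¹ h⁻¹)
    free catalyst ⇌ dormant form (K = 0.580, k = 0.755 h⁻¹)
    free catalyst → spent catalyst B (k = 1.09 h⁻¹)

The flask holds 19.5% of target at 12 h, against 19.2% from s. South adds 12 points, east −0.035 points, north-west −0.87 points and north −0.059 points, leaving 19.5% after east and 19.5% after north. In the neighbour flask with 0.1 mol% of free catalyst, s gives 13.8% of target at 12.0 h, against 14.8%. In the asked flask at 12.0 h, the substrate's half-life by its forward step alone is 33 d, far longer than the 1.25 h of target by its forward first-order passing into isomer of the product A. At that 12.0 h the flask keeps 0.0309% of its catalyst free, and its substrate stands at 27%.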